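The earlier runs and the new flask are calculated for substances that don't exist; noise was put on by code.

Time can be set aside here. The complex with one exchanged stands at a fork, and if its onward rate goes with the incoming ligand, dividing its rate of loss to side product by that onward rate cancels both the clock and the complex, leaving a ratio that falls as incoming ligand rises.

| flask | starting complex | incoming ligand | leaving ligand | remark | time |
|---|---|---|---|---|---|
| Wednesday's | 5 mM | 4.5 mM | 25 mM | run made earlier |  |
| Sunday's | 5 mM | 16 mM | 25 mM | run made earlier |  |
| autumn | 5.0 mM | 7.50 mM | 25.0 mM |  | 3.0 min |
| winter | 5.0 mM | 19.0 mM | 25.0 mM |  | 3.0 min |

| run | time / s | complex with three exchanged / % |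
|---|---|---|
| Wednesday's | 20.0 | 0 |
| Wednesday's | 40.0 | 3.0 |
| Wednesday's | 50.0 | 1.4 |
| Wednesday's | 80.0 | 1.8 |
| Wednesday's | 90.0 | 3.8 |
| Wednesday's | 120 | 4.6 |
| Sunday's | 10.0 | 6.0 |
| Sunday's | 20.0 | 14.6 |
| Sunday's | 40.0 | 29.3 |
| Sunday's | 50.0 | 30.8 |
| Sunday's | 80.0 | 39.7 |
| Sunday's | 90.0 | 41.3 |
| Sunday's | 120 | 43.4 |

(each reading ± 1 percentage point)

1. which of the two there is more of at the end, autumn (complex with three exchanged / side product)
2. which of the two there is more of at the end, winter (complex with three exchanged / side product)
3. complex with three exchanged at the end, in percent of the starting complex charged, autumn
4. complex with three exchanged at the end, in percent of the starting complex charged, winter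

- the numbers in the tables scatter with a standard deviation of 1 percentage point
- steps thought possible: starting complex + incoming ligand <-> leaving ligand + complex with one exchanged; complex with one exchanged + incoming ligand <-> leaving ligand + complex with two exchanged; complex with two exchanged + incoming ligand <-> leaving ligand + complex with three exchanged; complex with one exchanged -> side product

My reckoning uses those two rates and no others. Sunday's run reads 43.4 % at 120 s; I count the rest as side product, though none of it was measured. A complex with three exchanged takes 3 incoming ligands and a side product takes one, so Sunday's 3.20 charges of incoming ligand averaged 2.27 charges, halfway between start and end. The branch level, the incoming ligand at which this reckoning has side product and complex with three exchanged forming equally, then reads 2.96 charges of 5 mM, and the branch level over the ligand present is the selectivity factor. Autumn starts at 1.50 charges, below that level, and winter at 3.80, above it. Letting the ligand fall as the whole charge reacts, I get 21.1 % complex with three exchanged for autumn and 48.8 % for winter, so my reckoning has side product ahead in both flasks.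

The forecast differs from these figures: it gives 15 % with side product ahead in autumn and 54 % with complex with three exchanged ahead in winter, on its own level of 12 mM, holding that “The side product branches from the once-exchanged complex, so its share should fall as free incoming ligand rises.”

Autumn ends with 43.7 % side product and 12.6 % complex with three exchanged; winter ends with 30.2 % and 53.6 %. Both forecast choices and both forecast amounts hold.

    starting complex + incoming ligand ⇌ leaving ligand + complex with one exchanged (K = 3.30, k = 9.50 M⁻¹ s⁻¹)
    complex with one exchanged + incoming ligand ⇌ leaving ligand + complex with two exchanged (K = 7.20, k = 13.0 M⁻¹ s⁻¹)
    complex with two exchanged + incoming ligand ⇌ leaving ligand + complex with three exchanged (K = 28.0, k = 3.40 M⁻¹ s⁻¹)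
    complex with one exchanged → side product (k = 0.0190 s⁻¹)

With 34 % of autumn's incoming ligand left, its mean is 1.00 charges, so the branch level gives a side product to complex with three exchanged ratio of 2.96, and autumn stands at 3.46. At 3.00 min in autumn the level over the ligand then standing gives 5.85, while the loss to side product over the forward onward step alone is 0.58; the level was read from what Sunday's run accumulated, the other figure from forward rates at the fork. In the flask like autumn with 1.2 mM of starting complex, the level, held at its concentration, is 12.3 of that flask's charges against a mean ligand of 5.39, a ratio of 2.28. That flask gives 40.8 % side product and 36.7 % complex with three exchanged, so side product leads, at about half the reckoned ratio.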